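Ring B (C1, C5–C10) is opened at C1–C10: quaternary C1 adjoins the C5–C6 bond and stands 1,3 to oxygen-bearing C9, the pattern a Claisen shift leaves behind. Enol ether 10, an oxolane whose oxygen links C6 to C9 and which carries the exocyclic C9=C10 methylidene next to the ring A cyclopentenyl unit C5=C1, rearranges on heating: C1–C10 forms, the seven-membered ring closes, the C6 configuration is relayed to C1, and a C9 ketone and a C5=C6 alkene emerge. The alkene later receives H5 and O6 on the face opposite the angular methyl; the ketone brings in C14 and the C9 hydroxyl.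

Key step: step 6

Remarks: Daucane numbering is used throughout (ring A: C1–C5; ring B: C1, C5–C10; C14 = exocyclic methylene carbon). β is the face of the C1 methyl, α the opposite face; "hydroazulane" means the bicyclo[5.3.0]decane core. Assumption: the C9 configuration of 12–17 is left open (either epimer serves), because C9 is returned to the ketone in step 12.

Step 1
Reactants: 1 2-bromo-3-methylcyclopent-2-en-1-one; 2 ethylene glycol
Product: 3 6-bromo-7-methyl-1,4-dioxaspiro[4.4]non-6-ene
Conditions: p-TsOH·H2O (cat.), benzene, reflux, Dean–Stark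
Reagents that add atoms: none
Why: Acid-catalysed ketalisation with azeotropic removal of water; the bromine-bearing double bond should stay in place and no stereocentre is formed.

Step 2
Reactants: 4 methyl 4-chloro-4-oxobutanoate
Product: 5 methyl 4-[methoxy(methyl)amino]-4-oxobutanoate
Conditions: MeNHOMe·HCl, pyridine, CH2Cl2, 0 °C → rt
Reagents that add atoms: N,O-dimethylhydroxylamine hydrochloride, CNOC.Cl
Why: N-acylation of the hydroxylamine by the acid chloride gives the Weinreb amide and leaves the methyl ester untouched.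

Step 3
Reactants: 3 6-bromo-7-methyl-1,4-dioxaspiro[4.4]non-6-ene; 5 methyl 4-[methoxy(methyl)amino]-4-oxobutanoate
Product: 7 methyl 4-(7-methyl-1,4-dioxaspiro[4.4]non-6-en-6-yl)-4-oxobutanoate, via vinyllithium 6 (not isolated)
Conditions: n-BuLi, THF, −78 °C; then 5, −78 → −40 °C; aq. NH4Cl
Reagents that add atoms: n-butyllithium, [Li]CCCC (supplies the lithium of 6)
Why: Bromine–lithium exchange gives the masked α-keto vinyl anion, which attacks the Weinreb amide in preference to the ester at −78 °C and is held as a chelated adduct until work-up releases the ketone (Weinreb ketone synthesis).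

Step 4
Reactants: 7 methyl 4-(7-methyl-1,4-dioxaspiro[4.4]non-6-en-6-yl)-4-oxobutanoate
Product: 9 (5S)-5-(7-methyl-1,4-dioxaspiro[4.4]non-6-en-6-yl)oxolan-2-one, via hydroxy ester 8 (not isolated)
Conditions: (R)-2-methyl-CBS-oxazaborolidine (0.2 equiv), BH3·SMe2, THF, −30 °C; MeOH; then t-BuOK (5 mol%), THF, 0 °C
Reagents that add atoms: none
Why: Corey–Bakshi–Shibata reduction in which the fully substituted cyclopentenyl group acts as the large and the CH2 chain as the small substituent, so the (R)-catalyst should deliver hydride to the face that gives the 6S alcohol 8, which then closes to the five-membered lactone by alkoxide-catalysed transesterification.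

Step 5
Reactants: 9 (5S)-5-(7-methyl-1,4-dioxaspiro[4.4]non-6-en-6-yl)oxolan-2-one
Product: 10 (2S)-2-(7-methyl-1,4-dioxaspiro[4.4]non-6-en-6-yl)-5-methylideneoxolane
Conditions: Cp2TiMe2 (2.5 equiv), toluene, pyridine (trace), 70 °C, dark; pentane, filtration through basic Al2O3
Reagents that add atoms: dimethyltitanocene Cp2TiMe2, [CH3-].[CH3-].[Ti+4].c1cc[cH-]c1.c1cc[cH-]c1
Why: Petasis methylenation, in which Cp2Ti=CH2 formed by loss of methane converts the lactone carbonyl into the exocyclic enol ether under non-acidic conditions that leave the ketal, the alkene and the C6 stereocentre untouched.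

Step 6
Reactants: 10 (2S)-2-(7-methyl-1,4-dioxaspiro[4.4]non-6-en-6-yl)-5-methylideneoxolane
Product: 11 (1R)-4,4-ethylenedioxy-1-methyl-Δ5-hydroazulen-9-one (ring B enone: C9 ketone, C5=C6 alkene, C4 dioxolane, quaternary C1)
Conditions: toluene (0.02 M, degassed), i-Pr2NEt (1 mol%), base-washed sealed tube, 180 °C
Reagents that add atoms: none
Why: Concerted suprafacial [3,3] sigmatropic shift of the allyl vinyl ether C10=C9–O–C6–C5=C1 through the six-centre array imposed by the oxolane tether: C10 bonds to C1 as the C6–O bond breaks, and the ether oxygen becomes the C9 carbonyl. It is the Claisen ring expansion by which 2-methylidene-5-vinyloxolanes give cyclohept-4-enones, applied here to a fully substituted alkene terminus. Ring B closes as a seven-membered carbocycle by sigmatropic two-atom enlargement of the five-membered oxolane, a pericyclic closure in which the C7–C8 tether forces a cis C5=C6 alkene inside the new ring. The only new stereocentre, quaternary C1, is controlled by C6: bond making and bond breaking occur on one face of the C6–C5=C1 unit and C7 must lie on the C1 side, so the 6S ether can only give the 1R ketone. The step needs the [3,3] path to beat acid-induced migration of the exocyclic double bond into the oxolane ring and ionisation of the allylic C6–O bond; a non-polar solvent, base-treated glass and a trace of amine should secure this, and the gain of a C=O bond makes the shift irreversible.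

Step 7
Reactants: 11 (1R)-4,4-ethylenedioxy-1-methyl-Δ5-hydroazulen-9-one
Product: 12 4,4-ethylenedioxy-1β-methyl-9-(triethylsilyloxy)-Δ5-hydroazulene (C9 epimers)
Conditions: Et3SiH, RhCl(PPh3)3 (2 mol%), benzene, 60 °C
Reagents that add atoms: triethylsilane, CC[SiH](CC)CC
Why: Rhodium-catalysed hydrosilylation of the ketone gives the silyl ether directly and without acid, masking C9 against borane while the ketal and the hindered trisubstituted alkene stay intact; the C9 configuration is immaterial.

Step 8
Reactants: 12 4,4-ethylenedioxy-1β-methyl-9-(triethylsilyloxy)-Δ5-hydroazulene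
Product: 14 6α-hydroxy-5α-H trans-fused ketal bearing 9-OSiEt3 (C9 epimers), via C6 alkylborane 13 (not isolated)
Conditions: BH3·THF (3 equiv), THF, 0 °C → rt; then NaOH, H2O2, 0 °C → rt
Reagents that add atoms: borane–tetrahydrofuran, B (boron of 13); hydrogen peroxide, OO (O6 of 14)
Why: Brown hydroboration–oxidation: boron adds to the less substituted C6 and hydrogen to C5 in a syn manner from the α face, the β face of C5 being flanked by the angular methyl on C1, and oxidation with retention should give the trans-fused 5α-H,6α-OH pattern.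

Step 9
Reactants: 14 6α-hydroxy-5α-H trans-fused ketal bearing 9-OSiEt3
Product: 15 6α-(tert-butyldimethylsilyloxy) ether of 14 (C9 epimers)
Conditions: TBSOTf, 2,6-lutidine, CH2Cl2, −40 → 0 °C
Reagents that add atoms: tert-butyldimethylsilyl triflate, CC(C)(C)[Si](C)(C)OS(=O)(=O)C(F)(F)F
Why: Silylation of the hindered secondary alcohol with a silyl triflate and a hindered pyridine base, without touching any stereocentre.

Step 10
Reactants: 15 6α-(tert-butyldimethylsilyloxy) ether of 14
Product: 16 6α-(tert-butyldimethylsilyloxy)-9-hydroxy-1β-methyl-5α-H-hydroazulan-4-one (C9 epimers)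
Conditions: PPTS, acetone–H2O (9:1), 55 °C
Reagents that add atoms: water, O
Why: Mild acid hydrolysis removes the triethylsilyl ether and the dioxolane, while the hindered secondary tert-butyldimethylsilyl ether should survive and the weak acid avoids β-elimination and epimerisation at C5.

Step 11
Reactants: 16 6α-(tert-butyldimethylsilyloxy)-9-hydroxy-1β-methyl-5α-H-hydroazulan-4-one
Product: 17 6α-(tert-butyldimethylsilyloxy)-14-nordaucane-4β,9-diol (4α-isopropyl; C9 epimers)
Conditions: i-PrMgCl, CeCl3 (dried), THF, −78 → −20 °C; aq. NH4Cl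
Reagents that add atoms: isopropylmagnesium chloride, CC(C)[Mg]Cl
Why: Organocerium (Imamoto) 1,2-addition: the weakly basic reagent should add to the enolisable cyclopentanone from the α face past the small H5, the β face being screened by C6 with its silyloxy group and by the C1 methyl, which sets the 4β-hydroxy-4α-isopropyl centre (one further equivalent is consumed by the C9 hydroxyl).

Step 12
Reactants: 17 6α-(tert-butyldimethylsilyloxy)-14-nordaucane-4β,9-diol
Product: 18 4β-hydroxy-6α-(tert-butyldimethylsilyloxy)-14-nordaucan-9-one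
Conditions: Dess–Martin periodinane, NaHCO3, CH2Cl2, 0 °C → rt
Reagents that add atoms: none
Why: Dess–Martin oxidation of the only secondary hydroxyl; the tertiary C4 alcohol and the silyl ether are inert and both C9 epimers converge on one ketone.

Step 13
Reactants: 18 4β-hydroxy-6α-(tert-butyldimethylsilyloxy)-14-nordaucan-9-one
Product: 22 4β-hydroxy-6α-(tert-butyldimethylsilyloxy)dauc-8(14)-en-9-one, via dilithium enolate 19 (not isolated), via Mannich base 20 (not isolated), via methiodide 21 (not isolated)
Conditions: LDA (2.3 equiv), THF, −78 °C; CH2=NMe2+ I−, −78 °C → rt; then MeI, CH2Cl2, rt; then aq. NaHCO3, rt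
Reagents that add atoms: lithium diisopropylamide, [Li]N(C(C)C)C(C)C (lithium of 19); N,N-dimethylmethyleneiminium iodide, C=[N+](C)C.[I-]; iodomethane, CI (N-methyl of 21)
Why: Eschenmoser methylenation: LDA removes the hydroxyl proton and then, under kinetic control, a proton from the less hindered C8 methylene (C10 is neopentyl-like beside quaternary C1); Mannich aminomethylation of the enolate, N-methylation and E1cB loss of trimethylamine give the exocyclic enone.

Step 14
Reactants: 22 4β-hydroxy-6α-(tert-butyldimethylsilyloxy)dauc-8(14)-en-9-one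
Product: 23 4β,6α-dihydroxydauc-8(14)-en-9-one
Conditions: HF·pyridine, pyridine, THF, 0 °C → rt
Reagents that add atoms: none
Why: Fluoride-mediated desilylation under buffered, weakly acidic conditions that should spare the enone and the tertiary alcohol.

Step 15
Reactants: 24 4-hydroxybenzoic acid
Product: 26 4-[(tert-butyldimethylsilyl)oxy]benzoic acid, via bis-silyl derivative 25 (not isolated)
Conditions: TBSCl (2.4 equiv), imidazole, DMF, rt; then K2CO3, THF–MeOH–H2O, rt; citric acid to pH 4
Reagents that add atoms: tert-butyldimethylsilyl chloride, CC(C)(C)[Si](C)(C)Cl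
Why: Silylation of both the phenol and the acid followed by selective mild hydrolysis of the labile silyl ester leaves the phenol silyl ether.

Step 16
Reactants: 23 4β,6α-dihydroxydauc-8(14)-en-9-one; 26 4-[(tert-butyldimethylsilyl)oxy]benzoic acid
Product: 28 4β-hydroxy-9-oxodauc-8(14)-en-6α-yl 4-[(tert-butyldimethylsilyl)oxy]benzoate, via mixed anhydride 27 (not isolated)
Conditions: 2,4,6-Cl3C6H2COCl, Et3N, toluene, rt; then 23, DMAP, toluene, rt → 40 °C
Reagents that add atoms: 2,4,6-trichlorobenzoyl chloride, O=C(Cl)c1c(Cl)cc(Cl)cc1Cl (acyl group of 27)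
Why: Yamaguchi esterification: DMAP attacks the unshielded aroyl carbonyl of the mixed anhydride and the acylpyridinium acylates the secondary C6 hydroxyl with retention, while the tertiary C4 hydroxyl does not react and no C9 hydroxyl is yet present to compete.

Step 17
Reactants: 28 4β-hydroxy-9-oxodauc-8(14)-en-6α-yl 4-[(tert-butyldimethylsilyl)oxy]benzoate
Product: 29 4β,9β-dihydroxydauc-8(14)-en-6α-yl 4-[(tert-butyldimethylsilyl)oxy]benzoate
Conditions: NaBH4, CeCl3·7H2O, MeOH, −78 °C
Reagents that add atoms: none
Why: Luche reduction gives 1,2-reduction of the enone only, and hydride should reach C9 from the α face because the 1,3-related angular methyl blocks the β trajectory, setting the 9β-hydroxyl; the aryl ester and silyl ether are stable at −78 °C.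

Step 18
Reactants: 29 4β,9β-dihydroxydauc-8(14)-en-6α-yl 4-[(tert-butyldimethylsilyl)oxy]benzoate
Product: 30 (1R,4R,5S,6S,9R)-4β,9β-dihydroxydauc-8(14)-en-6α-yl 4-hydroxybenzoate (CNP0164257.2)
Conditions: KHF2, MeOH, rt
Reagents that add atoms: none
Why: Bifluoride in methanol cleaves the phenolic silyl ether selectively; the hindered ester, the allylic alcohol and the tertiary alcohol should be unaffected.

Compound list
1 | 2-bromo-3-methylcyclopent-2-en-1-one | CC1=C(Br)C(=O)CC1 | starting material
2 | ethylene glycol | OCCO | starting material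
3 | 6-bromo-7-methyl-1,4-dioxaspiro[4.4]non-6-ene | CC1=C(Br)C2(CC1)OCCO2 | intermediate
4 | methyl 4-chloro-4-oxobutanoate | COC(=O)CCC(=O)Cl | starting material
5 | methyl 4-[methoxy(methyl)amino]-4-oxobutanoate | COC(=O)CCC(=O)N(C)OC | intermediate
6 | 6-lithio-7-methyl-1,4-dioxaspiro[4.4]non-6-ene (vinyllithium, not isolated) | [Li]C1=C(C)CCC12OCCO2 | intermediate
7 | methyl 4-(7-methyl-1,4-dioxaspiro[4.4]non-6-en-6-yl)-4-oxobutanoate | COC(=O)CCC(=O)C1=C(C)CCC12OCCO2 | intermediate
8 | methyl (4S)-4-hydroxy-4-(7-methyl-1,4-dioxaspiro[4.4]non-6-en-6-yl)butanoate (not isolated) | COC(=O)CC[C@H](O)C1=C(C)CCC12OCCO2 | intermediate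
9 | (5S)-5-(7-methyl-1,4-dioxaspiro[4.4]non-6-en-6-yl)oxolan-2-one | O=C1CC[C@H](O1)C2=C(C)CCC23OCCO3 | intermediate
10 | (2S)-2-(7-methyl-1,4-dioxaspiro[4.4]non-6-en-6-yl)-5-methylideneoxolane | C=C1CC[C@H](O1)C2=C(C)CCC23OCCO3 | intermediate
11 | (1R)-4,4-ethylenedioxy-1-methyl-Δ5-hydroazulen-9-one | C[C@]12CCC3(OCCO3)C1=CCCC(=O)C2 | intermediate
12 | 4,4-ethylenedioxy-1β-methyl-9-(triethylsilyloxy)-Δ5-hydroazulene (C9 epimers) | CC[Si](CC)(CC)OC1CCC=C2[C@](C)(CCC23OCCO3)C1 | intermediate
13 | C6 alkylborane: 6α-BH2, 5α-H adduct of 12 (not isolated) | CC[Si](CC)(CC)OC1CC[C@H](B)[C@@H]2[C@](C)(CCC23OCCO3)C1 | intermediate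
14 | 6α-hydroxy-5α-H trans-fused ketal bearing 9-OSiEt3 (C9 epimers) | CC[Si](CC)(CC)OC1CC[C@H](O)[C@@H]2[C@](C)(CCC23OCCO3)C1 | intermediate
15 | 6α-(tert-butyldimethylsilyloxy) ether of 14 (C9 epimers) | CC[Si](CC)(CC)OC1CC[C@H](O[Si](C)(C)C(C)(C)C)[C@@H]2[C@](C)(CCC23OCCO3)C1 | intermediate
16 | 6α-(tert-butyldimethylsilyloxy)-9-hydroxy-1β-methyl-5α-H-hydroazulan-4-one (C9 epimers) | OC1CC[C@H](O[Si](C)(C)C(C)(C)C)[C@@H]2[C@](C)(CCC2=O)C1 | intermediate
17 | 6α-(tert-butyldimethylsilyloxy)-14-nordaucane-4β,9-diol (C9 epimers) | OC1CC[C@H](O[Si](C)(C)C(C)(C)C)[C@@H]2[C@](C)(CC[C@@]2(O)C(C)C)C1 | intermediate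
18 | 4β-hydroxy-6α-(tert-butyldimethylsilyloxy)-14-nordaucan-9-one | O=C1CC[C@H](O[Si](C)(C)C(C)(C)C)[C@@H]2[C@](C)(CC[C@@]2(O)C(C)C)C1 | intermediate
19 | dilithium C8 enolate/C4 alkoxide of 18 (not isolated) | [Li]OC1=CC[C@H](O[Si](C)(C)C(C)(C)C)[C@@H]2[C@](C)(CC[C@@]2(O[Li])C(C)C)C1 | intermediate
20 | 8-(dimethylaminomethyl) ketone, Mannich base (C8 epimers, not isolated) | CN(C)CC1C[C@H](O[Si](C)(C)C(C)(C)C)[C@@H]2[C@](C)(CC[C@@]2(O)C(C)C)CC1=O | intermediate
21 | 8-(trimethylammoniomethyl) ketone iodide (not isolated) | C[N+](C)(C)CC1C[C@H](O[Si](C)(C)C(C)(C)C)[C@@H]2[C@](C)(CC[C@@]2(O)C(C)C)CC1=O.[I-] | intermediate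
22 | 4β-hydroxy-6α-(tert-butyldimethylsilyloxy)dauc-8(14)-en-9-one | C=C1C[C@H](O[Si](C)(C)C(C)(C)C)[C@@H]2[C@](C)(CC[C@@]2(O)C(C)C)CC1=O | intermediate
23 | 4β,6α-dihydroxydauc-8(14)-en-9-one | C=C1C[C@H](O)[C@@H]2[C@](C)(CC[C@@]2(O)C(C)C)CC1=O | intermediate
24 | 4-hydroxybenzoic acid | O=C(O)c1ccc(O)cc1 | starting material
25 | tert-butyldimethylsilyl 4-[(tert-butyldimethylsilyl)oxy]benzoate (not isolated) | CC(C)(C)[Si](C)(C)OC(=O)c1ccc(O[Si](C)(C)C(C)(C)C)cc1 | intermediate
26 | 4-[(tert-butyldimethylsilyl)oxy]benzoic acid | CC(C)(C)[Si](C)(C)Oc1ccc(cc1)C(=O)O | intermediate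
27 | 4-[(tert-butyldimethylsilyl)oxy]benzoic 2,4,6-trichlorobenzoic anhydride (not isolated) | CC(C)(C)[Si](C)(C)Oc1ccc(cc1)C(=O)OC(=O)c1c(Cl)cc(Cl)cc1Cl | intermediate
28 | 4β-hydroxy-9-oxodauc-8(14)-en-6α-yl 4-[(tert-butyldimethylsilyl)oxy]benzoate | C=C1C[C@H](OC(=O)c2ccc(O[Si](C)(C)C(C)(C)C)cc2)[C@@H]2[C@](C)(CC[C@@]2(O)C(C)C)CC1=O | intermediate
29 | 4β,9β-dihydroxydauc-8(14)-en-6α-yl 4-[(tert-butyldimethylsilyl)oxy]benzoate | C=C1C[C@H](OC(=O)c2ccc(O[Si](C)(C)C(C)(C)C)cc2)[C@@H]2[C@](C)(CC[C@@]2(O)C(C)C)C[C@H]1O | intermediate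
30 | (1R,4R,5S,6S,9R)-4β,9β-dihydroxydauc-8(14)-en-6α-yl 4-hydroxybenzoate | C=C1C[C@H](OC(=O)c2ccc(O)cc2)[C@@H]2[C@](C)(CC[C@@]2(O)C(C)C)C[C@H]1O | target

Total step count: 18. Longest linear sequence: 16 steps (steps 1, 3–14, 16–18, from 1 to 30).

Steps most likely to fail

Step 6. The [3,3] shift may be outpaced by migration of the exocyclic double bond into the oxolane ring under traces of acid, or by heterolysis of the allylic C6–O bond, and crowding at the fully substituted C1 terminus raises the barrier. The fallback sets out from 10 and replaces the purely thermal step by an organoaluminium-promoted reductive ring expansion. i-Bu3Al in CH2Cl2 at −78 °C → rt binds the ring oxygen, should trigger the same C1–C10 bond formation at low temperature, and reduces the aluminium-bound C9 carbonyl by β-hydride transfer to give the 9-hydroxy-Δ5 ketal F1. TESCl and imidazole then convert it into 12, where the route is rejoined; 11 and step 7 are bypassed.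

Step 8. Borane may also approach from the face of the angular methyl, because the ring B methylenes C8 and C10 lie beneath the α face, or the hindered, ketal-deactivated alkene may react sluggishly. The fallback delivers silicon and hydrogen intramolecularly from a C9 α-oxygen, which can reach C6 only across the α face, as the ring oxygen did in 10. It sets out from 11: thermodynamic reduction (Li, NH3, t-BuOH, −78 °C) should give the equatorial 9α-alcohol F2, and HMe2SiCl with Et3N gives the 9α-dimethylsilyl ether F3. Intramolecular hydrosilylation (H2PtCl6 cat., toluene, 60 °C) then forms the bridged oxasilane F4 with silicon on C6α and hydrogen on C5α. Tamao–Fleming oxidation (H2O2, KF, KHCO3, THF–MeOH) gives the 6α,9α-diol F5, and selective silylation of the unhindered C9 hydroxyl (TESCl, imidazole, −20 °C) returns to 14 as its 9α epimer.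

Step 11. The secondary organometallic may enolise the hindered ketone or reduce it by β-hydride transfer instead of adding, with loss of material or epimerisation at C5. The fallback uses an sp2 nucleophile without β-hydrogens: from 16, isopropenylmagnesium bromide with CeCl3 (THF, −78 °C) should give the isopropenyl carbinol F6 by the same α-face attack. Hydrogenation (H2, PtO2, EtOAc) of the only alkene then present gives 17.

Further compounds
F1 | step 6 | 4,4-ethylenedioxy-1β-methyl-Δ5-hydroazulen-9-ol (C9 epimers) | OC1CCC=C2[C@](C)(CCC23OCCO3)C1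
F2 | step 8 | 4,4-ethylenedioxy-1β-methyl-Δ5-hydroazulen-9α-ol | C1CC=C2[C@](C)(CCC23OCCO3)C[C@@H]1O
F3 | step 8 | 9α-(dimethylsilyloxy) ether of F2 | C1CC=C2[C@](C)(CCC23OCCO3)C[C@@H]1O[SiH](C)C
F4 | step 8 | bridged oxasilane (Si on C6α, O on C9α, 5α-H) | C1C[C@H]([Si]4(C)C)[C@@H]2[C@](C)(CCC23OCCO3)C[C@@H]1O4
F5 | step 8 | 4,4-ethylenedioxy-1β-methyl-5α-H-hydroazulane-6α,9α-diol | C1C[C@H](O)[C@@H]2[C@](C)(CCC23OCCO3)C[C@@H]1O
F6 | step 11 | 4α-isopropenyl-6α-(tert-butyldimethylsilyloxy)-1β-methyl-5α-H-hydroazulane-4β,9-diol | OC1CC[C@H](O[Si](C)(C)C(C)(C)C)[C@@H]2[C@](C)(CC[C@@]2(O)C(C)=C)C1
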